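**Retrosynthetic overview**
1. Enabling feature (germacrane numbering: ring C1–C10, C14 = ester carbon on C10, C15 = CH2OH carbon on C4, C11/C12/C13 = lactone unit on C7, lactone oxygen on C6): the ring atoms C10=C1–C2–C3–C4=C5 form a 1,5-diene whose ends C5 and C10 are also linked through C6–C7–C8–C9. Joining C5 to C10 turns the ten-membered ring into a 1,2-dialkenylcyclohexane, so C2–C3 is the σ-bond made by a Cope-type [3,3] shift, and C14 on C10 can be the trace of an oxygen (C10 ketone → enol triflate → CO).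
2. Disconnections, backwards: α-methylene lactone ⇒ oxidative lactonisation of a C6/C12 diol; C14 ester ⇒ carbonylation of the C10 enol triflate; cyclodec-4-en-10-one ⇒ anionic oxy-Cope ring expansion of cyclohexanol 22 (C2–C3 made, C5–C10 broken).
3. Cyclohexanol 22: stereocentres C5–C8 from one Diels–Alder reaction (1-alkoxy-3-silyloxy diene + β-boryl enone, boron = latent 6-OH); C9 and C10 from OsO4 dihydroxylation of the C9=C10 alkene after vinylation of C10.
4. Ring order: cyclohexene (Diels–Alder) → temporary trans-γ-lactone O6–C15 (carrier for the C3 methylene) → ten-membered carbocycle by six-to-ten ring expansion (the six-membered ring is consumed) → α-methylene-γ-butyrolactone O6–C12 last.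

Key step: step 17

Remark: germacrane numbers and the α/β descriptors of the target (6α-O, 7β-C, 8β-O, 9α-O) are used for all ring intermediates (cyclohexane ring = C5–C10); but-3-yn-2-ol is used as the racemate because its carbinol centre is oxidised in step 2.

Step 1
Reactants: 1 but-3-yn-2-ol (racemate)
Product: 2 (E)-4-(pinacolboryl)but-3-en-2-ol (racemate)
Conditions: B2pin2 (1.1 equiv), CuCl (5 mol%), Xantphos (5 mol%), NaOtBu (10 mol%), MeOH (2 equiv), THF, 25 °C
Reagents that add atoms: bis(pinacolato)diboron, CC1(C)OB(OC1(C)C)B1OC(C)(C)C(C)(C)O1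
Why: copper-catalysed formal hydroboration (syn borylcupration of the terminal alkyne with boron on the terminal carbon, then protonolysis by methanol with retention) should give the (E)-alkenylboronate and tolerates the free hydroxyl.

Step 2
Reactants: 2 (E)-4-(pinacolboryl)but-3-en-2-ol
Product: 3 (E)-4-(pinacolboryl)but-3-en-2-one
Conditions: 1,1,1-triacetoxy-1,1-dihydro-1,2-benziodoxol-3(1H)-one (1.2 equiv), CH2Cl2, 0 → 25 °C
Reagents that add atoms: none
Why: hypervalent-iodine oxidation of a secondary allylic alcohol under neutral conditions should give the enone without touching the C–B bond or the E geometry.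

Step 3
Reactants: 4 4-methoxybenzyl alcohol; 5 but-3-yn-2-one
Product: 6 (E)-4-[(4-methoxybenzyl)oxy]but-3-en-2-one
Conditions: PMe3 (10 mol%), CH2Cl2, 0 → 25 °C
Reagents that add atoms: none
Why: phosphine-catalysed oxa-Michael addition of the alcohol to the ynone should give the thermodynamically preferred (E)-β-alkoxy enone.

Step 4
Reactants: 6 (E)-4-[(4-methoxybenzyl)oxy]but-3-en-2-one
Product: 7 methyl (E)-6-[(4-methoxybenzyl)oxy]-4-oxohex-5-enoate
Conditions: LiN(iPr)2 (1.1 equiv), THF, −78 °C; methyl bromoacetate, −78 → −40 °C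
Reagents that add atoms: methyl bromoacetate, COC(=O)CBr
Why: kinetic deprotonation of the only enolisable position (the methyl group of the vinylogous ester) and SN2 alkylation of the lithium enolate (enolate alkylation) add the future C4/C15 unit.

Step 5
Reactants: 7 methyl (E)-6-[(4-methoxybenzyl)oxy]-4-oxohex-5-enoate
Product: 8 methyl (3Z,5E)-6-[(4-methoxybenzyl)oxy]-4-(triisopropylsilyloxy)hexa-3,5-dienoate
Conditions: iPr3SiOSO2CF3 (1.2 equiv), Et3N (2 equiv), Et2O, 0 °C
Reagents that add atoms: triisopropylsilyl trifluoromethanesulfonate, CC(C)[Si](OS(=O)(=O)C(F)(F)F)(C(C)C)C(C)C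
Why: soft enolisation (silyl triflate/amine) of the ketone toward its only α-CH2 should give the 1-alkoxy-3-silyloxy diene as the (3Z)-enol ether, which places the CH2CO2Me group "outside" on the diene terminus.

Step 6
Reactants: 8 diene; 3 (E)-4-(pinacolboryl)but-3-en-2-one
Product: 9 cycloadduct (cyclohex-9-ene: 5β-CH2CO2Me 6α-Bpin 7β-acetyl 8β-OPMB 10-OSi(iPr)3)
Conditions: oxazaborolidinium triflimide from α,α-diphenylprolinol, tri(o-tolyl)boroxine and HN(SO2CF3)2 (10 mol%, the catalyst enantiomer that gives cycloadduct 9), CH2Cl2, −78 °C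
Reagents that add atoms: none
Why: Lewis-acid-catalysed endo-selective Diels–Alder reaction: the nucleophilic diene terminus bearing CH2CO2Me (future C5) bonds to the boron-bearing β-carbon (C6) and the alkoxy terminus (C8) to the acyl-bearing carbon (C7); the endo-acetyl transition state with both terminal diene substituents outside sets 8-OPMB, 7-acetyl and 5-CH2CO2Me mutually cis, the (E)-dienophile sets 6-B trans to 7-acetyl, and the absolute configuration comes from the enone face left open by the chiral boron Lewis acid (the antipodal catalyst would give the mirror-image series).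

Step 7
Reactants: 9 cycloadduct
Product: 10 C10 enol triflate
Conditions: CsF (2 equiv), PhN(SO2CF3)2 (1.3 equiv), 1,2-dimethoxyethane, 25 °C
Reagents that add atoms: N-phenylbis(trifluoromethanesulfonimide), O=S(=O)(N(c1ccccc1)S(=O)(=O)C(F)(F)F)C(F)(F)F
Why: fluoride cleaves the Si–O bond and the regiodefined caesium enolate should be O-sulfonylated before β-elimination of the C8 ether can compete (one-pot silyl enol ether → enol triflate conversion).

Step 8
Reactants: 10 C10 enol triflate
Product: 11 C9=C10–C1=C2 diene (10-vinylcyclohex-9-ene)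
Conditions: tributyl(vinyl)stannane (1.3 equiv), Pd(PPh3)4 (5 mol%), LiCl (3 equiv), THF, 60 °C
Reagents that add atoms: tributyl(vinyl)stannane, C=C[Sn](CCCC)(CCCC)CCCC
Why: Stille coupling of the alkenyl triflate (oxidative addition to zerovalent palladium, transmetalation, reductive elimination) should install C1/C2 while the alkyl boronate, ketone and ester stay inert under base-free conditions.

Step 9
Reactants: 11 10-vinylcyclohex-9-ene methyl ketone
Product: 12 side-chain enol triflate (7β-C(OSO2CF3)=CH2)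
Conditions: KN(SiMe3)2 (1.1 equiv), THF, −78 °C; PhN(SO2CF3)2 (1.2 equiv), −78 → −20 °C
Reagents that add atoms: N-phenylbis(trifluoromethanesulfonimide), O=S(=O)(N(c1ccccc1)S(=O)(=O)C(F)(F)F)C(F)(F)F
Why: kinetic deprotonation of the methyl ketone at its CH3 (future C13) and O-triflation should give the 1,1-disubstituted enol triflate, whereas enolisation toward C7, which would open β-elimination of the C8 ether, is disfavoured at −78 °C.

Step 10
Reactants: 12 side-chain enol triflate
Product: 14 trans-γ-lactone O6–C15, via hydroxy ester 13 (not isolated)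
Conditions: NaBO3·4H2O (3 equiv), THF/H2O 1:1, 25 °C; then DBU (0.2 equiv), toluene, 40 °C
Reagents that add atoms: sodium perborate, [Na+].[Na+].O[B-]1(O)OO[B-](O)(O)OO1
Why: perborate oxidation of the secondary alkylboronate proceeds with retention to the 6α-alcohol, which should lactonise onto the trans-diequatorial CH2CO2Me group under amidine catalysis, protecting O6 and activating C4.

Step 11
Reactants: 14 trans-γ-lactone
Product: 17 α-methylene lactone (C3=C4), via Mannich base 15 (not isolated), via methiodide 16 (not isolated)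
Conditions: LiN(SiMe3)2 (1.2 equiv), THF, −78 °C; CH2=NMe2+ I− (−78 → 0 °C); then MeI, MeOH, 25 °C; then aq. NaHCO3, CH2Cl2, 25 °C
Reagents that add atoms: dimethylmethyleneiminium iodide, C=[N+](C)C.[I-]
Why: Mannich aminomethylation of the lactone lithium enolate, N-methylation and Hofmann-type elimination are the standard α-methylenation sequence and should introduce C3 as an electron-poor alkene that survives the next step.

Step 12
Reactants: 17 α-methylene lactone
Product: 18 9α,10α-diol (10β-vinyl)
Conditions: OsO4 (2 mol%), N-methylmorpholine N-oxide (1.1 equiv), acetone/H2O 8:1, 0 °C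
Reagents that add atoms: N-methylmorpholine N-oxide, C[N+]1([O-])CCOCC1; water, O
Why: catalytic syn-dihydroxylation by electrophilic OsO4 should select the trisubstituted, electron-rich C9=C10 alkene over the terminal vinyl group and the two electron-poor alkenes, and attack from the α-face, anti to the pseudo-axial allylic 8β-ether and the 5β-substituent, sets 9α-OH and the tertiary 10α-OH with the vinyl group β.

Step 13
Reactants: 18 9α,10α-diol
Product: 19 diol with complete C7 side chain (7β-C(=CH2)CH2OCH2OCH3)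
Conditions: Bu3SnCH2OCH2OCH3 (1.5 equiv), Pd(PPh3)4 (10 mol%), LiCl (3 equiv), 1,4-dioxane, 90 °C
Reagents that add atoms: tributyl[(methoxymethoxy)methyl]stannane, COCOC[Sn](CCCC)(CCCC)CCCC
Why: Stille coupling that transfers the activated α-alkoxymethyl group to the enol triflate should build the C11(=C13)–C12–O unit without base, so the lactone and the free diol are untouched.

Step 14
Reactants: 19 diol lactone
Product: 20 tetraol (6α-OH 9α-OH 10α-OH 15-OH)
Conditions: iBu2AlH (6 equiv), CH2Cl2, −78 → 0 °C; aq. KNaC4H4O6 (potassium sodium tartrate)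
Reagents that add atoms: none
Why: 1,2-reduction of the α-methylene lactone by the aluminium hydride (lactol, then alcohol) should give the 2-methylene-1,4-diol, that is the C4(=C3H2)–C15H2OH arm and free 6-OH.

Step 15
Reactants: 20 tetraol
Product: 21 15-O-silyl ether
Conditions: tBuMe2SiCl (1.05 equiv), imidazole, CH2Cl2, −20 °C
Reagents that add atoms: tert-butyldimethylsilyl chloride, CC(C)(C)[Si](C)(C)Cl
Why: silylation is sterically selective for the single primary (allylic) hydroxyl over two hindered secondary and one tertiary hydroxyl.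

Step 16
Reactants: 21 15-O-silyl ether
Product: 22 6,9-bis-O-methoxymethyl ether (oxy-Cope substrate)
Conditions: CH3OCH2Cl (6 equiv), iPr2NEt (8 equiv), Bu4NI (cat.), CH2Cl2, 0 → 40 °C
Reagents that add atoms: chloromethyl methyl ether, COCCl
Why: O-alkylation with the α-halo ether should cap both secondary hydroxyls as non-migrating acetals while the far more hindered tertiary allylic 10-OH stays free for the key step.

Step 17
Reactants: 22 oxy-Cope substrate
Product: 24 (4E)-cyclodec-4-en-10-one, via potassium enolate 23 (not isolated)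
Conditions: KH (3 equiv), 18-crown-6 (3 equiv), THF, 0 → 25 °C; then sat. aq. NH4Cl, −78 °C
Reagents that add atoms: none
Why: Deprotonation of the tertiary 10-OH gives a crown-separated potassium alkoxide whose O− weakens the C5–C10 bond and triggers a charge-accelerated [3,3]-sigmatropic shift of the C3=C4–C5–C10–C1=C2 diene (anionic oxy-Cope rearrangement, the reaction type known for 1,2-dialkenylcyclohexanol → cyclodec-5-enone ring expansion); C2–C3 forms as C5–C10 breaks, giving the C1=C10 enolate 23, which is protonated to ketone 24. The ten-membered ring is closed as a four-atom ring expansion of the six-membered ring through a chair-like six-centre transition state, so no medium-ring cyclisation entropy is paid. No stereocentre is created (C5 and C10 become trigonal, C6–C9 are untouched), but the C4=C5 geometry is fixed: in the reacting cyclohexane chair the C5 alkenyl group is equatorial and the cis C10 vinyl group axial, which places the ring bond C5–C6 on the inside of the chair transition state and should give the ring-cis (4E) alkene of the target, while the enolate is formed ring-trans and its geometry is erased on purpose by protonation. The selectivity needed is for this chair over its ring-flipped partner (which would give the ring-trans C4=C5 isomer), and it is secured by the all-trans 5β/6α/7β substituents, which are all equatorial only in the productive chair, the alternative forcing the branched C5 and C7 groups syn-diaxial. Chemoselectivity should be clean because 10-OH is the only free hydroxyl, the C10-vinyl/C5-alkenyl pair is the only 1,5-diene, and the acetal, benzyl and silyl ethers are base-stable and cannot migrate to the alkoxide.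

Step 18
Reactants: 24 cyclodec-4-en-10-one
Product: 25 (1(10)E,4E)-dienyl triflate
Conditions: LiN(iPr)2 (1.2 equiv), THF, −78 °C; N-(5-chloropyridin-2-yl)bis(trifluoromethanesulfonimide) (1.3 equiv), −78 °C
Reagents that add atoms: N-(5-chloropyridin-2-yl)bis(trifluoromethanesulfonimide), O=S(=O)(N(c1ccc(Cl)cn1)S(=O)(=O)C(F)(F)F)C(F)(F)F
Why: kinetic enolisation at the unhindered C1 methylene (not at the alkoxylated C9) followed by O-triflation should give the enol triflate with C2 and C9 cis, because the medium ring, which already holds the cis C4=C5 bond, disfavours a trans C1=C10 bond (ketone → enol triflate).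

Step 19
Reactants: 25 dienyl triflate
Product: 26 C14 methyl ester
Conditions: Pd(OAc)2 (5 mol%), PPh3 (10 mol%), CO (1 atm), MeOH, Et3N, DMF, 50 °C
Reagents that add atoms: carbon monoxide, [C-]#[O+]; methanol, CO
Why: palladium-catalysed methoxycarbonylation of the alkenyl triflate (oxidative addition, CO insertion, methanolysis) proceeds with retention of alkene geometry and should give the (1(10)E)-enoate of the target.

Step 20
Reactants: 26 C14 methyl ester
Product: 27 8β-alcohol
Conditions: DDQ (1.5 equiv), CH2Cl2/pH 7 phosphate buffer 10:1, 0 °C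
Reagents that add atoms: none
Why: oxidative cleavage of the 4-methoxybenzyl ether (benzylic hydride abstraction, hydrolysis of the oxocarbenium ion) should free only O8, the acetal and silyl ethers being inert.

Step 21
Reactants: 27 8β-alcohol
Product: 28 8β-isobutyrate
Conditions: (iPrCO)2O (3 equiv), DMAP (0.3 equiv), Et3N, CH2Cl2, 25 °C
Reagents that add atoms: isobutyric anhydride, CC(C)C(=O)OC(=O)C(C)C
Why: nucleophile-catalysed acylation of the only free hydroxyl installs the C8 ester.

Step 22
Reactants: 28 8β-isobutyrate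
Product: 29 6α,9α,12-triol
Conditions: Me2BBr (6 equiv), CH2Cl2, −78 °C; then THF/aq. NaHCO3
Reagents that add atoms: none
Why: the bromoborane should cleave all three methoxymethyl acetals at −78 °C (boron activation of the acetal oxygen, bromide attack), conditions under which the silyl ether, the esters and the alkenes survive.

Step 23
Reactants: 29 6α,9α,12-triol
Product: 32 9α-hydroxy α-methylene lactone, via hydroxy aldehyde 30 (not isolated), via lactol 31 (not isolated)
Conditions: TEMPO (0.2 equiv), PhI(OAc)2 (3 equiv), CH2Cl2, 25 °C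
Reagents that add atoms: none
Why: oxoammonium oxidation is selective for the primary allylic 12-OH; the aldehyde is trapped by the 6α-OH as the five-membered lactol, which is oxidised on to the lactone (oxidative lactonisation), while the hindered secondary 9-OH should react more slowly.

Step 24
Reactants: 32 9α-hydroxy α-methylene lactone
Product: 33 9α-acetate (15-O-silyl ether of the target)
Conditions: Ac2O, pyridine, DMAP (cat.), CH2Cl2, 0 → 25 °C
Reagents that add atoms: acetic anhydride, CC(=O)OC(C)=O
Why: acetylation of the remaining secondary hydroxyl installs the C9 ester under conditions the α-methylene lactone tolerates.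

Step 25
Reactants: 33 15-O-silyl ether of the target
Product: 34 target CNP0242134.2
Conditions: HF·pyridine, pyridine, THF, 0 °C
Reagents that add atoms: none
Why: buffered fluoride desilylation of the primary allylic silyl ether should leave the three esters and the Michael-acceptor lactone intact.

**Compound list**
1 | but-3-yn-2-ol (racemate) | CC(O)C#C | starting material
2 | (E)-4-(4,4,5,5-tetramethyl-1,3,2-dioxaborolan-2-yl)but-3-en-2-ol (racemate) | CC(O)/C=C/B1OC(C)(C)C(C)(C)O1 | intermediate
3 | (E)-4-(4,4,5,5-tetramethyl-1,3,2-dioxaborolan-2-yl)but-3-en-2-one | CC(=O)/C=C/B1OC(C)(C)C(C)(C)O1 | intermediate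
4 | 4-methoxybenzyl alcohol | COc1ccc(CO)cc1 | starting material
5 | but-3-yn-2-one | CC(=O)C#C | starting material
6 | (E)-4-[(4-methoxybenzyl)oxy]but-3-en-2-one | CC(=O)/C=C/OCc1ccc(OC)cc1 | intermediate
7 | methyl (E)-6-[(4-methoxybenzyl)oxy]-4-oxohex-5-enoate | COC(=O)CCC(=O)/C=C/OCc1ccc(OC)cc1 | intermediate
8 | methyl (3Z,5E)-6-[(4-methoxybenzyl)oxy]-4-(triisopropylsilyloxy)hexa-3,5-dienoate | COC(=O)C/C=C(\O[Si](C(C)C)(C(C)C)C(C)C)/C=C/OCc1ccc(OC)cc1 | intermediate
9 | methyl [7β-acetyl-8β-(4-methoxybenzyloxy)-6α-(pinacolboryl)-10-(triisopropylsilyloxy)cyclohex-9-en-5β-yl]acetate | CC(C)[Si](C(C)C)(C(C)C)OC1=C[C@@H](OCc2ccc(OC)cc2)[C@@H](C(C)=O)[C@H](B3OC(C)(C)C(C)(C)O3)[C@H]1CC(=O)OC | intermediate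
10 | methyl [7β-acetyl-8β-(4-methoxybenzyloxy)-6α-(pinacolboryl)-10-(trifluoromethylsulfonyloxy)cyclohex-9-en-5β-yl]acetate | O=S(=O)(OC1=C[C@@H](OCc2ccc(OC)cc2)[C@@H](C(C)=O)[C@H](B3OC(C)(C)C(C)(C)O3)[C@H]1CC(=O)OC)C(F)(F)F | intermediate
11 | methyl [7β-acetyl-8β-(4-methoxybenzyloxy)-6α-(pinacolboryl)-10-vinylcyclohex-9-en-5β-yl]acetate | C=CC1=C[C@@H](OCc2ccc(OC)cc2)[C@@H](C(C)=O)[C@H](B3OC(C)(C)C(C)(C)O3)[C@H]1CC(=O)OC | intermediate
12 | methyl [8β-(4-methoxybenzyloxy)-6α-(pinacolboryl)-7β-[1-(trifluoromethylsulfonyloxy)vinyl]-10-vinylcyclohex-9-en-5β-yl]acetate | C=CC1=C[C@@H](OCc2ccc(OC)cc2)[C@@H](C(=C)OS(=O)(=O)C(F)(F)F)[C@H](B3OC(C)(C)C(C)(C)O3)[C@H]1CC(=O)OC | intermediate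
13 | methyl [6α-hydroxy-8β-(4-methoxybenzyloxy)-7β-[1-(trifluoromethylsulfonyloxy)vinyl]-10-vinylcyclohex-9-en-5β-yl]acetate | C=CC1=C[C@@H](OCc2ccc(OC)cc2)[C@@H](C(=C)OS(=O)(=O)C(F)(F)F)[C@H](O)[C@H]1CC(=O)OC | intermediate (not isolated)
14 | trans-fused γ-lactone of 13 (O6–C15(=O)–C4H2–C5) | C=CC1=C[C@@H](OCc2ccc(OC)cc2)[C@@H](C(=C)OS(=O)(=O)C(F)(F)F)[C@H](OC(=O)C3)[C@H]13 | intermediate
15 | lactone 14 with CH2NMe2 on C4 (C4 epimers, centre lost in the same step) | C=CC1=C[C@@H](OCc2ccc(OC)cc2)[C@@H](C(=C)OS(=O)(=O)C(F)(F)F)[C@H](OC(=O)C3CN(C)C)[C@H]13 | intermediate (not isolated)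
16 | trimethylammonium iodide of 15 | C=CC1=C[C@@H](OCc2ccc(OC)cc2)[C@@H](C(=C)OS(=O)(=O)C(F)(F)F)[C@H](OC(=O)C3C[N+](C)(C)C)[C@H]13.[I-] | intermediate (not isolated)
17 | α-methylene lactone (C3=C4) of 14 | C=CC1=C[C@@H](OCc2ccc(OC)cc2)[C@@H](C(=C)OS(=O)(=O)C(F)(F)F)[C@H](OC(=O)C3=C)[C@H]13 | intermediate
18 | 9α,10α-dihydroxy-10β-vinyl cyclohexane lactone from 17 | O[C@]1(C=C)[C@H](O)[C@@H](OCc2ccc(OC)cc2)[C@@H](C(=C)OS(=O)(=O)C(F)(F)F)[C@H](OC(=O)C3=C)[C@H]13 | intermediate
19 | diol 18 with 7β-[3-(methoxymethoxy)prop-1-en-2-yl] in place of the enol triflate | O[C@]1(C=C)[C@H](O)[C@@H](OCc2ccc(OC)cc2)[C@@H](C(=C)COCOC)[C@H](OC(=O)C3=C)[C@H]13 | intermediate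
20 | (5β,6α,7β,8β,9α,10α)-5-(3-hydroxyprop-1-en-2-yl)-8-(4-methoxybenzyloxy)-7-[3-(methoxymethoxy)prop-1-en-2-yl]-10-vinylcyclohexane-6,9,10-triol | O[C@]1(C=C)[C@H](O)[C@@H](OCc2ccc(OC)cc2)[C@@H](C(=C)COCOC)[C@H](O)[C@H]1C(=C)CO | intermediate
21 | 15-O-tert-butyldimethylsilyl ether of 20 | O[C@]1(C=C)[C@H](O)[C@@H](OCc2ccc(OC)cc2)[C@@H](C(=C)COCOC)[C@H](O)[C@H]1C(=C)CO[Si](C)(C)C(C)(C)C | intermediate
22 | 6α,9α-bis(methoxymethoxy) ether of 21 (10α-hydroxy-10β-vinyl-5β-alkenylcyclohexane) | O[C@]1(C=C)[C@H](OCOC)[C@@H](OCc2ccc(OC)cc2)[C@@H](C(=C)COCOC)[C@H](OCOC)[C@H]1C(=C)CO[Si](C)(C)C(C)(C)C | intermediate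
23 | potassium (1(10)Z,4E)-enolate of 24 (C2 and C9 trans) | COCO[C@@H]1/C=C(/CO[Si](C)(C)C(C)(C)C)CC/C=C(\[O-])[C@H](OCOC)[C@@H](OCc2ccc(OC)cc2)[C@H]1C(=C)COCOC.[K+] | intermediate (not isolated)
24 | (4E)-6α,9α-bis(methoxymethoxy)-8β-(4-methoxybenzyloxy)-7β-[3-(methoxymethoxy)prop-1-en-2-yl]-4-[(tert-butyldimethylsilyloxy)methyl]cyclodec-4-en-10-one | COCO[C@@H]1/C=C(/CO[Si](C)(C)C(C)(C)C)CCCC(=O)[C@H](OCOC)[C@@H](OCc2ccc(OC)cc2)[C@H]1C(=C)COCOC | intermediate
25 | (1(10)E,4E)-cyclodeca-1(10),4-dien-10-yl trifluoromethanesulfonate from 24 | COCO[C@@H]1/C=C(/CO[Si](C)(C)C(C)(C)C)CC/C=C(/OS(=O)(=O)C(F)(F)F)[C@H](OCOC)[C@@H](OCc2ccc(OC)cc2)[C@H]1C(=C)COCOC | intermediate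
26 | methyl (1(10)E,4E)-cyclodeca-1(10),4-diene-10-carboxylate (C14 ester) with the ether pattern of 24 | COCO[C@@H]1/C=C(/CO[Si](C)(C)C(C)(C)C)CC/C=C(/C(=O)OC)[C@H](OCOC)[C@@H](OCc2ccc(OC)cc2)[C@H]1C(=C)COCOC | intermediate
27 | 8β-alcohol from 26 | COCO[C@@H]1/C=C(/CO[Si](C)(C)C(C)(C)C)CC/C=C(/C(=O)OC)[C@H](OCOC)[C@@H](O)[C@H]1C(=C)COCOC | intermediate
28 | 8β-isobutyrate of 27 | COCO[C@@H]1/C=C(/CO[Si](C)(C)C(C)(C)C)CC/C=C(/C(=O)OC)[C@H](OCOC)[C@@H](OC(=O)C(C)C)[C@H]1C(=C)COCOC | intermediate
29 | 6α,9α,12-triol (8β-isobutyrate, 15-O-silyl ether, C14 methyl ester) | O[C@@H]1/C=C(/CO[Si](C)(C)C(C)(C)C)CC/C=C(/C(=O)OC)[C@H](O)[C@@H](OC(=O)C(C)C)[C@H]1C(=C)CO | intermediate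
30 | 12-aldehyde of 29 | O[C@@H]1/C=C(/CO[Si](C)(C)C(C)(C)C)CC/C=C(/C(=O)OC)[C@H](O)[C@@H](OC(=O)C(C)C)[C@H]1C(=C)C=O | intermediate (not isolated)
31 | 6α,12-lactol of 30 (C12 epimers) | C=C1C(O)O[C@@H]2/C=C(/CO[Si](C)(C)C(C)(C)C)CC/C=C(/C(=O)OC)[C@H](O)[C@@H](OC(=O)C(C)C)[C@@H]12 | intermediate (not isolated)
32 | 9-deacetyl-15-O-(tert-butyldimethylsilyl) target (9α-hydroxy-12,6α-olide) | C=C1C(=O)O[C@@H]2/C=C(/CO[Si](C)(C)C(C)(C)C)CC/C=C(/C(=O)OC)[C@H](O)[C@@H](OC(=O)C(C)C)[C@@H]12 | intermediate
33 | 15-O-(tert-butyldimethylsilyl) ether of the target | C=C1C(=O)O[C@@H]2/C=C(/CO[Si](C)(C)C(C)(C)C)CC/C=C(/C(=O)OC)[C@H](OC(C)=O)[C@@H](OC(=O)C(C)C)[C@@H]12 | intermediate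
34 | CNP0242134.2: methyl (1(10)E,4E)-9α-acetoxy-15-hydroxy-8β-(isobutyryloxy)-12-oxo-germacra-1(10),4,11(13)-trien-12,6α-olid-14-oate | C=C1C(=O)O[C@@H]2/C=C(/CO)CC/C=C(/C(=O)OC)[C@H](OC(C)=O)[C@@H](OC(=O)C(C)C)[C@@H]12 | target

**Step count and risks**
Total: 25 steps. Longest linear sequence: 23 steps (steps 3–25, from 4-methoxybenzyl alcohol and but-3-yn-2-one); steps 1–2 are a two-step branch that joins at step 6.

Step 6 (Diels–Alder). The strong cationic boron Lewis acid may ionise the vinylogous acetal of diene 8 or divert the reaction into a stepwise Michael/ring-closure path, with loss of endo- and enantiocontrol. The fallback uses covalent auxiliary control without any Lewis acid and sets out from diene 8. Commercial (E)-3-(pinacolboryl)acrylic acid is activated with pivaloyl chloride/Et3N as (2E)-3-(pinacolboryl)prop-2-enoic pivalic anhydride F1, which N-acylates lithiated (S)-4-benzyl-1,3-oxazolidin-2-one to give (S)-4-benzyl-3-[(2E)-3-(pinacolboryl)prop-2-enoyl]-1,3-oxazolidin-2-one F2. Heating 8 with F2 in toluene at 80 °C (uncatalysed, endo by secondary-orbital control) should favour the N-acyl oxazolidinone cycloadduct F3 with the configuration of 9; the minor diastereomer is removed by chromatography, which secures enantiopurity. LiSEt (THF, 0 °C) converts F3 into the S-ethyl thioester F4, and Fukuyama coupling (MeZnI, PdCl2(PPh3)2, toluene) gives methyl ketone 9, where the route is rejoined.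

Step 17 (oxy-Cope). The alkoxide may fragment heterolytically at C5–C10 (an allyl anion at C5 would expel the C6 ether), or some material may react through the ring-flipped chair. The fallback is the neutral, electrophile-triggered version of the same ring expansion and sets out from 22: PdCl2(PhCN)2 (10 mol%), THF, 25 °C. Divalent palladium activates the unsubstituted C1=C2 vinyl group, the 2-substituted C3=C4 alkene attacks it in a chair-like cyclisation that makes C2–C3 and develops positive charge at the tertiary C4, and C5–C10 cleavage assisted by the free hydroxyl gives ketone 24 without any alkoxide. No new compound arises (F0) and the route is rejoined at 24.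

Step 18 (enol triflate). Enolisation may give the ring-trans enolate (wrong C1=C10 geometry) or occur toward C9, followed by β-elimination of the C8 ether. The fallback is a Shapiro reaction, in which regiochemistry and geometry follow from syn-deprotonation, and it sets out from 24. Condensation with 2,4,6-triisopropylbenzenesulfonohydrazide (THF, 25 °C) gives the arylsulfonylhydrazone F5; n-BuLi (2.2 equiv, THF/TMEDA, −78 → 0 °C) deprotonates C1 syn to the sulfonamide nitrogen and, after loss of sulfinate and N2, gives the ring-cis C10 alkenyllithium F6, which is quenched with methyl chloroformate. This gives ester 26 directly, where the route is rejoined (25 is bypassed).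

Further compounds
F1 | step 6 | (2E)-3-(4,4,5,5-tetramethyl-1,3,2-dioxaborolan-2-yl)prop-2-enoic 2,2-dimethylpropanoic anhydride | CC(C)(C)C(=O)OC(=O)/C=C/B1OC(C)(C)C(C)(C)O1
F2 | step 6 | (S)-4-benzyl-3-[(2E)-3-(4,4,5,5-tetramethyl-1,3,2-dioxaborolan-2-yl)prop-2-enoyl]-1,3-oxazolidin-2-one | O=C(/C=C/B1OC(C)(C)C(C)(C)O1)N2[C@@H](Cc3ccccc3)COC2=O
F3 | step 6 | N-acyl oxazolidinone analogue of 9 (7β-C(=O)-[(S)-4-benzyl-2-oxo-oxazolidin-3-yl]) | CC(C)[Si](C(C)C)(C(C)C)OC1=C[C@@H](OCc2ccc(OC)cc2)[C@@H](C(=O)N3[C@@H](Cc4ccccc4)COC3=O)[C@H](B5OC(C)(C)C(C)(C)O5)[C@H]1CC(=O)OC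
F4 | step 6 | S-ethyl thioester analogue of 9 (7β-C(=O)SEt) | CC(C)[Si](C(C)C)(C(C)C)OC1=C[C@@H](OCc2ccc(OC)cc2)[C@@H](C(=O)SCC)[C@H](B3OC(C)(C)C(C)(C)O3)[C@H]1CC(=O)OC
F0 | step 17 | none | none
F5 | step 18 | 2,4,6-triisopropylbenzenesulfonylhydrazone of ketone 24 (C=N geometry not fixed) | COCO[C@@H]1/C=C(/CO[Si](C)(C)C(C)(C)C)CCCC(=NNS(=O)(=O)c2c(C(C)C)cc(C(C)C)cc2C(C)C)[C@H](OCOC)[C@@H](OCc3ccc(OC)cc3)[C@H]1C(=C)COCOC
F6 | step 18 | (1(10),4)-dienyl-10-lithium from F5 (C2 and C9 cis) | COCO[C@@H]1/C=C(/CO[Si](C)(C)C(C)(C)C)CC/C=C(/[Li])[C@H](OCOC)[C@@H](OCc2ccc(OC)cc2)[C@H]1C(=C)COCOC
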